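The constants are made up; the rest is arithmetic.

I compared the flasks by their catalyst.

| flask | G | X | time | remark |
|---|---|---|---|---|
| north | 0.10 M (fed, over 1.20 h) | 0.18 mM | 1.5 h | a stirred flask in which G is dosed at a steady rate over 1.20 h without added volume, worked up at 1.5 h |
| west | 0.10 M | 0.18 mM |  | one stirred flow tank at steady state, fed with the mixture as stated, mean residence time 1.5 h |
| south | 0.10 M | 0.18 mM | 1.5 h | everything together in a closed stirred flask, run for 1.5 h |

    G + X → X + Q (k1 = 460 M⁻¹ min⁻¹)
    X → Z (k2 = 0.062 min⁻¹)
    X + Q → X + L (k3 = 200 M⁻¹ min⁻¹)
    2 X → X2 (k4 = 100 M⁻¹ min⁻¹)

* the set-up with the highest share of Q in all that became Q or L, at the outlet or at the end ("none" if the first two lie within 2 percentage points) (north / west / south / none)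
* share of Q in all that became Q or L, at the outlet or at the end, north
* share of Q in all that became Q or L, at the outlet or at the end, west
* share of Q in all that became Q or L, at the outlet or at the end, south

- two of one species on the left: rate k times its square, two consumed each time
- the stated concentrations are those of everything mixed, before any reaction; amounts are the same in each set-up
- the feed brings no volume worth counting
- run time (north): 1.5 h

- At the start of the south flask, G falls with the pseudo-first-order constant 0.0828 min⁻¹ and Q falls with 0.0360 min⁻¹; both constants are proportional to [X], so both slow as [X] falls.
- [X] falls by the second step at 0.062 min⁻¹ and, at the start, by the fourth at 0.0360 min⁻¹, and the latter shrinks with [X].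
- The mean life of X against the second step, 16.1 min, is shorter than the run of 90 min, so I integrated [X] out to long times: ln(one plus the ratio of those two constants), divided by the fourth step's starting constant, gave 12.7 min.
- This is the effective time, the span at the charged [X] that gives the same integral of [X] over time.
- Working with the fraction left, I put it into the exponentials of the south flask: G left was 34.9%, Q was 50.2%, and the share was 77.1%.
- In the west tank, the balance of X gave a steady [X] of 0.0256 mM, so its effective time was 12.8 min and its share 68.5%.
- In the north flask I reckoned crudely: taking G to grow in step with the effective time, Q grows as the square of that time and L as its cube, so L over Q is a third of the product of the constant for Q and the effective time, and the share is 86.8%; that ranked north first.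
- The forecast gave north as best, with 89.5%, 68.5% and 77.2% for north, west and south, on the grounds that “Q is lost to L in proportion to how long it sits with live X”; my north share was lower than its figure.
- The simulation gave north as best, with 89.7%, 68.5% and 77.2% for north, west and south.
- In the south flask, the first and third steps ran together over my effective time of 12.7 min, and the end stood, in percent of the G charged, at G 35.0%, Q 50.2% and L 14.8%, while in the north flask they ran as G was dosed, and G ended at 83.8% with L at 1.67%. In the west tank, with the reckoned [X] of 0.0256 mM and effective time of 12.8 min, G stood at 48.6%, Q at 35.2% and L at 16.2%.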